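The route rests on one disconnection. The tetrahydrofuran ring of the target (C7–O–C10 with the C8–C9 bridge) is a reduced 2-methyl-5-alkylfuran, and C4–C5–C6 of the seven-membered carbocycle is an oxyallyl cation. A single intramolecular [4+3] cycloaddition forms C4–C10 and C6–C7. It closes the cyclopentane (C1–C4, C10) and the oxygen-bridged cycloheptene, and it sets C4, C7 and C10 under the influence of C1. The precursor is an open-chain furan whose C1 carries the silyl-protected C11–C12 side chain and a C2–C3 tether ending in a tertiary alpha-chloro methyl ketone. The C5 carbonyl then serves to oxygenate C6 and is deleted by radical deoxygenation.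

Key step: step 7

Atom labels: C1 = cyclopentane CH carrying the side chain; C2, C3 = cyclopentane CH2; C4 = quaternary carbon with methyl; C5 = CH2 of the target; C6 = carbinol CH; C7 = methyl-bearing ether carbon; C8, C9 = two-carbon bridge; C10 = ring-fusion ether carbon; C11 = side-chain CH; C12 = CH2O.

Assumption: 11 is carried as both C4 epimers (one drawn) because ionisation flattens C4. Compounds 15 and 16 are carried as C6 epimers until the equilibration in step 9.

Step 1
Reactants: 1 methyl (R)-3-hydroxy-2-methylpropanoate
Product: 2 methyl (R)-3-(tert-butyldimethylsilyloxy)-2-methylpropanoate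
Conditions: TBSCl, imidazole, CH2Cl2, 0 °C to rt
Reagents that add atoms: tert-butyldimethylsilyl chloride, CC(C)(C)[Si](C)(C)Cl
Why: Imidazole-promoted silylation of a primary alcohol is routine and touches neither the ester nor the C11 stereocentre.

Step 2
Reactants: 2 methyl (R)-3-(tert-butyldimethylsilyloxy)-2-methylpropanoate
Product: 3 (R)-3-(tert-butyldimethylsilyloxy)-2-methylpropanal
Conditions: i-Bu2AlH (1.05 equiv), CH2Cl2, −78 °C; aq. potassium sodium tartrate; used crude
Reagents that add atoms: none
Why: Partial reduction of an ester with one equivalent of i-Bu2AlH stops at the aldehyde oxidation level at −78 °C, and immediate use of the crude aldehyde guards the enolisable C11 centre.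

Step 3
Reactants: 3 (R)-3-(tert-butyldimethylsilyloxy)-2-methylpropanal; 4 (triphenylphosphoranylidene)acetaldehyde
Product: 5 (2E,4S)-5-(tert-butyldimethylsilyloxy)-4-methylpent-2-enal
Conditions: toluene, 80 °C
Reagents that add atoms: none
Why: Wittig olefination with a stabilised formyl ylide is E-selective and needs no added base, so C11 is preserved and the enal is reached without a redox detour.

Step 4
Reactants: 5 (2E,4S)-5-(tert-butyldimethylsilyloxy)-4-methylpent-2-enal; 6 2-methylfuran (excess)
Product: 7 (3R,4S)-5-(tert-butyldimethylsilyloxy)-4-methyl-3-(5-methylfuran-2-yl)pentanal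
Conditions: (2R,5R)-5-benzyl-2-tert-butyl-3-methylimidazolidin-4-one·CF3CO2H (20 mol %), CH2Cl2/i-PrOH, −20 °C
Reagents that add atoms: none
Why: Iminium-catalysed asymmetric Friedel–Crafts alkylation: the benzyl arm of the (2R,5R)-catalyst screens one face of the E-iminium ion, so the free C5 position of the furan attacks C1 from the open face and sets C1 as R (syn to the C11 methyl), while the E-alkene leaves the resident C11 centre little allylic strain with which to oppose the catalyst.

Step 5
Reactants: 7 (3R,4S)-5-(tert-butyldimethylsilyloxy)-4-methyl-3-(5-methylfuran-2-yl)pentanal; 8 3-(triphenylphosphoranylidene)butan-2-one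
Product: 9 (3E,6R,7S)-8-(tert-butyldimethylsilyloxy)-3,7-dimethyl-6-(5-methylfuran-2-yl)oct-3-en-2-one
Conditions: toluene, 100 °C
Reagents that add atoms: none
Why: Wittig olefination of an unhindered aldehyde with a stabilised acyl ylide installs C4, its methyl group, C5 and C6 in one operation, and the alkene geometry is irrelevant because step 6 saturates it.

Step 6
Reactants: 9 (3E,6R,7S)-8-(tert-butyldimethylsilyloxy)-3,7-dimethyl-6-(5-methylfuran-2-yl)oct-3-en-2-one
Product: 11 furyl alpha-chloro ketone (6R,7S)-8-(tert-butyldimethylsilyloxy)-3-chloro-3,7-dimethyl-6-(5-methylfuran-2-yl)octan-2-one (C4 epimers; 3R epimer drawn), via triethylsilyl enol ether 10 (not isolated)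
Conditions: RhCl(PPh3)3 (1 mol %), Et3SiH (1.1 equiv), THF, 50 °C; then NCS, NaHCO3, 0 °C
Reagents that add atoms: triethylsilane, CC[SiH](CC)CC (silyl group present in 10 only); N-chlorosuccinimide, O=C1CCC(=O)N1Cl
Why: Rhodium-catalysed 1,4-hydrosilylation puts hydride on C3 and silicon on oxygen, so the enol ether double bond can lie only between C4 and C5, and electrophilic chlorination of this tetrasubstituted silyl enol ether by N-chlorosuccinimide at low temperature should outrun attack on the furan and place chlorine on C4 alone, whose configuration is of no consequence.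

Step 7
Reactants: 11 furyl alpha-chloro ketone
Product: 13 oxa-bridged tricyclic C5 ketone (C7–O–C10 bridge; C8=C9 olefin; C12 OTBS), via oxyallyl cation 12 (not isolated)
Conditions: Et3N (3 equiv), CF3CH2OH (0.02 M), 0 °C to rt
Reagents that add atoms: none
Why: Et3N enolises the ketone toward the C6 methyl group and the enolate, activated by hydrogen bonding from CF3CH2OH, expels the tertiary C4 chloride to give oxyallyl cation 12, a two-electron three-carbon unit that adds across the furan termini C10 and C7 on one face, in concert or by way of the oxocarbenium ion left after C4–C10 bonding. The closest known reaction type is the base-induced intramolecular [4+3] cycloaddition of furan-tethered alpha-halo ketones in fluorinated alcohols, and intermolecular cases starting from 3-chloro-3-methylbutan-2-one show that a fully substituted terminus can bond to a furan. The cyclopentane closes in a 5-exo manner when C4 meets C10 through the C1–C2–C3 tether, and the cycloheptenone closes by the second bond C6–C7 of the cycloaddition, the furan oxygen becoming the one-atom bridge. C10 and C7 are linked to each other by the suprafacial addition and their absolute sense comes from C1: in the reacting rotamer C2 rises toward the cation, the C1 hydrogen lies on the side of C9–H and the branched C11 group lies beside the bare ring oxygen, which minimises A(1,3) strain and puts side chain and bridging oxygen on one face of the new cyclopentane. C4 is set by the compact arrangement with the longer C3 chain in the outer (W) position of the cation and the methyl group in the inner one, which leaves C3 anti and the methyl syn to the oxygen bridge (cis-fused five-seven carbocycle); the extended alternative is disfavoured because it would push the inner methyl over C9. The step thus needs face selectivity, compact geometry and cycloaddition faster than solvent capture, Favorskii closure or loss of HCl; the short tether and the electron-rich 2,5-dialkylfuran secure the rate, whereas the two stereochemical preferences are reasoned but unproven and make this the one high-risk step.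

Step 8
Reactants: 13 oxa-bridged tricyclic C5 ketone
Product: 15 C6-hydroxy C5 ketone (C6 epimers), via potassium enolate 14 (not isolated)
Conditions: KN(SiMe3)2, THF, −78 °C; 2-(phenylsulfonyl)-3-phenyloxaziridine, −78 °C; AcOH
Reagents that add atoms: 2-(phenylsulfonyl)-3-phenyloxaziridine, O=S(=O)(N1OC1c1ccccc1)c1ccccc1; potassium bis(trimethylsilyl)amide, C[Si](C)(C)[N-][Si](C)(C)C.[K+] (potassium present in 14 only)
Why: Davis oxidation of the only enolate that the ketone can form (C4 is quaternary) delivers oxygen to C6 without touching the C8=C9 olefin, the poorly aligned C7–O bond resists beta-elimination at −78 °C, and the C6 configuration is left open because step 9 corrects it.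

Step 9
Reactants: 15 C6-hydroxy C5 ketone (C6 epimers)
Product: 17 equatorial C6 benzyloxymethyl ether of the C5 ketone, via C6-epimeric benzyloxymethyl ethers 16 (not isolated)
Conditions: BnOCH2Cl, i-Pr2NEt, Bu4NI (cat.), toluene, 60 °C; MeOH; then DBU, 60 °C
Reagents that add atoms: benzyl chloromethyl ether, ClCOCc1ccccc1
Why: O-Alkylation of the hindered ketol with the reactive chloromethyl ether under amine base gives a non-migrating, hydrogenolysable acetal ether, and enolate-mediated epimerisation with DBU then sets C6 under thermodynamic control, the equatorial ether (C6–O anti to C7–O, trans to the C4 methyl) being favoured because its axial epimer suffers a syn-diaxial clash with that methyl group.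

Step 10
Reactants: 17 equatorial C6 benzyloxymethyl ether of the C5 ketone
Product: 18 C5 alcohol (hydroxyl endo; toward the C8=C9 bridge)
Conditions: i-Bu2AlH, CH2Cl2, −78 °C; aq. potassium sodium tartrate
Reagents that add atoms: none
Why: Hydride reduction of the ketone by i-Bu2AlH should occur from the face of the oxygen bridge, away from the C8=C9 bridge, to give the endo alcohol, and the new C5 centre is erased in step 12 so that either epimer serves.

Step 11
Reactants: 18 C5 alcohol
Product: 21 C5 S-methyl xanthate, via sodium alkoxide 19 (not isolated), via sodium xanthate 20 (not isolated)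
Conditions: NaH, imidazole (cat.), THF, 0 °C to rt; CS2; MeI
Reagents that add atoms: carbon disulfide, S=C=S; iodomethane, CI; sodium hydride, [Na+].[H-] (sodium present in 19 and 20 only)
Why: Xanthate formation through the alkoxide uses the very small electrophile CS2, which suits the crowded C5 carbinol, and the acetal ether at C6 cannot migrate to the alkoxide as a silyl or acyl group could.

Step 12
Reactants: 21 C5 S-methyl xanthate
Product: 22 C5-deoxygenated tricycle (C6 OCH2OBn; C12 OTBS; C8=C9 olefin)
Conditions: Bu3SnH, AIBN (cat.), toluene, 100 °C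
Reagents that add atoms: none
Why: Barton–McCombie deoxygenation: stannyl radical addition to the thiocarbonyl group and fragmentation give a secondary C5 radical that abstracts hydrogen from Bu3SnH, a beta-alkoxy group is not expelled from a carbon radical, and hydrazone-type carbonyl removal, which could eliminate the C6 oxygen, is avoided.

Step 13
Reactants: 22 C5-deoxygenated tricycle
Product: 23 primary C12 alcohol (C6 OCH2OBn)
Conditions: Bu4NF, THF, rt
Reagents that add atoms: none
Why: Fluoride cleaves the only silyl ether and leaves the acetal ether, the olefin and the bridging ether untouched.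

Step 14
Reactants: 23 primary C12 alcohol; 24 4-(benzyloxy)-3-methoxybenzoic acid
Product: 25 C12 4-(benzyloxy)-3-methoxybenzoate (C6 OCH2OBn; C8=C9 olefin)
Conditions: EDC·HCl, DMAP, CH2Cl2, 0 °C to rt
Reagents that add atoms: none
Why: Carbodiimide/DMAP (Steglich-type) esterification meets a single free hydroxyl group, the primary C12 alcohol, and the phenol of the acid is masked as its benzyl ether.

Step 15
Reactants: 25 C12 4-(benzyloxy)-3-methoxybenzoate
Product: 26 target CNP0277205.1
Conditions: H2 (1 atm), Pd(OH)2/C, EtOH, rt
Reagents that add atoms: none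
Why: Heterogeneous hydrogenation saturates the strained C8=C9 olefin (no stereocentre arises) and hydrogenolyses the aryl benzyl ether and the benzyloxymethyl ether in the same operation, while the alkyl aryl ester and the saturated ether bridge are inert.

Compound list
1 | methyl (R)-3-hydroxy-2-methylpropanoate | OC[C@@H](C)C(=O)OC | starting material
2 | methyl (R)-3-(tert-butyldimethylsilyloxy)-2-methylpropanoate | CC(C)(C)[Si](C)(C)OC[C@@H](C)C(=O)OC | intermediate
3 | (R)-3-(tert-butyldimethylsilyloxy)-2-methylpropanal | CC(C)(C)[Si](C)(C)OC[C@@H](C)C=O | intermediate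
4 | (triphenylphosphoranylidene)acetaldehyde | O=CC=P(c1ccccc1)(c1ccccc1)c1ccccc1 | starting material
5 | (2E,4S)-5-(tert-butyldimethylsilyloxy)-4-methylpent-2-enal | CC(C)(C)[Si](C)(C)OC[C@@H](C)/C=C/C=O | intermediate
6 | 2-methylfuran | Cc1ccco1 | starting material
7 | (3R,4S)-5-(tert-butyldimethylsilyloxy)-4-methyl-3-(5-methylfuran-2-yl)pentanal | CC(C)(C)[Si](C)(C)OC[C@@H](C)[C@@H](CC=O)c1ccc(C)o1 | intermediate
8 | 3-(triphenylphosphoranylidene)butan-2-one | CC(=O)C(C)=P(c1ccccc1)(c1ccccc1)c1ccccc1 | starting material
9 | (3E,6R,7S)-8-(tert-butyldimethylsilyloxy)-3,7-dimethyl-6-(5-methylfuran-2-yl)oct-3-en-2-one | CC(C)(C)[Si](C)(C)OC[C@@H](C)[C@@H](C/C=C(\C)C(C)=O)c1ccc(C)o1 | intermediate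
10 | triethylsilyl enol ether, (6R,7S)-8-(tert-butyldimethylsilyloxy)-3,7-dimethyl-6-(5-methylfuran-2-yl)-2-(triethylsilyloxy)oct-2-ene, E/Z mixture | CC(C)(C)[Si](C)(C)OC[C@@H](C)[C@@H](CCC(C)=C(C)O[Si](CC)(CC)CC)c1ccc(C)o1 | intermediate
11 | furyl alpha-chloro ketone, (6R,7S)-8-(tert-butyldimethylsilyloxy)-3-chloro-3,7-dimethyl-6-(5-methylfuran-2-yl)octan-2-one, both C4 epimers, 3R epimer drawn | CC(C)(C)[Si](C)(C)OC[C@@H](C)[C@@H](CC[C@@](C)(Cl)C(C)=O)c1ccc(C)o1 | intermediate
12 | oxyallyl cation spanning C4–C5–C6, tethered to the furan through C1–C3 | CC(C)(C)[Si](C)(C)OC[C@@H](C)[C@@H](CC[C+](C)C([O-])=C)c1ccc(C)o1 | intermediate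
13 | oxa-bridged tricyclic C5 ketone with C8=C9 olefin; C11 side chain, bridging oxygen and C4 methyl on one face of the cyclopentane, C3 anti to the bridge | CC(C)(C)[Si](C)(C)OC[C@@H](C)[C@H]2CC[C@]3(C)C(=O)C[C@]4(C)C=C[C@]23O4 | intermediate
14 | potassium C5–C6 enolate of 13 | CC(C)(C)[Si](C)(C)OC[C@@H](C)[C@H]2CC[C@]3(C)C([O-])=C[C@]4(C)C=C[C@]23O4.[K+] | intermediate
15 | C6-hydroxy C5 ketone, C6 epimers | CC(C)(C)[Si](C)(C)OC[C@@H](C)[C@H]2CC[C@]3(C)C(=O)C(O)[C@]4(C)C=C[C@]23O4 | intermediate
16 | C6 benzyloxymethyl ethers of 15, C6 epimers | CC(C)(C)[Si](C)(C)OC[C@@H](C)[C@H]2CC[C@]3(C)C(=O)C(OCOCc5ccccc5)[C@]4(C)C=C[C@]23O4 | intermediate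
17 | C5 ketone with equatorial C6 benzyloxymethyl ether (C6–O anti to C7–O, trans to the C4 methyl) | CC(C)(C)[Si](C)(C)OC[C@@H](C)[C@H]2CC[C@]3(C)C(=O)[C@H](OCOCc5ccccc5)[C@]4(C)C=C[C@]23O4 | intermediate
18 | C5 alcohol, hydroxyl endo (toward C8=C9), C6 ether as in 17 | CC(C)(C)[Si](C)(C)OC[C@@H](C)[C@H]2CC[C@]3(C)[C@H](O)[C@H](OCOCc5ccccc5)[C@]4(C)C=C[C@]23O4 | intermediate
19 | sodium alkoxide of 18 | CC(C)(C)[Si](C)(C)OC[C@@H](C)[C@H]2CC[C@]3(C)[C@H]([O-])[C@H](OCOCc5ccccc5)[C@]4(C)C=C[C@]23O4.[Na+] | intermediate
20 | sodium xanthate of 18 | CC(C)(C)[Si](C)(C)OC[C@@H](C)[C@H]2CC[C@]3(C)[C@H](OC(=S)[S-])[C@H](OCOCc5ccccc5)[C@]4(C)C=C[C@]23O4.[Na+] | intermediate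
21 | C5 S-methyl xanthate | CC(C)(C)[Si](C)(C)OC[C@@H](C)[C@H]2CC[C@]3(C)[C@H](OC(=S)SC)[C@H](OCOCc5ccccc5)[C@]4(C)C=C[C@]23O4 | intermediate
22 | C5-deoxygenated tricycle, C6 OCH2OBn, C12 OTBS, C8=C9 olefin | CC(C)(C)[Si](C)(C)OC[C@@H](C)[C@H]2CC[C@]3(C)C[C@H](OCOCc5ccccc5)[C@]4(C)C=C[C@]23O4 | intermediate
23 | primary C12 alcohol, C6 OCH2OBn | OC[C@@H](C)[C@H]2CC[C@]3(C)C[C@H](OCOCc5ccccc5)[C@]4(C)C=C[C@]23O4 | intermediate
24 | 4-(benzyloxy)-3-methoxybenzoic acid | COc1cc(C(=O)O)ccc1OCc1ccccc1 | starting material
25 | C12 4-(benzyloxy)-3-methoxybenzoate, C6 OCH2OBn, C8=C9 olefin | COc1cc(C(=O)OC[C@@H](C)[C@H]2CC[C@]3(C)C[C@H](OCOCc5ccccc5)[C@]4(C)C=C[C@]23O4)ccc1OCc1ccccc1 | intermediate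
26 | CNP0277205.1, C12 vanillate with free equatorial C6 hydroxyl (C1 R, C4 R, C6 S, C7 S, C10 S, C11 S) | COc1cc(C(=O)OC[C@@H](C)[C@H]2CC[C@]3(C)C[C@H](O)[C@]4(C)CC[C@]23O4)ccc1O | target

Total step count: 15. Longest linear sequence: 15 steps, from 1 to 26. Compounds 4, 6, 8 and 24 are purchased.

Steps most likely to fail

Step 7. The cation may approach the other furan face, which would relieve contact between the C11 branch and the inner methyl. It may also react with the tether in the inner position, or be lost to solvent capture and dehydrochlorination. The fallback sets out from 11 and returns at 13. It exchanges the zwitterionic oxyallyl species in a protic basic medium for a 2-silyloxyallyl cation in an aprotic one. LiN(i-Pr)2 with Et3SiCl present (THF, −78 °C) should convert 11 into the kinetic enol silane on the methyl side, 2-(triethylsilyloxy)allyl chloride F1. AgClO4 in CH3NO2 at −20 °C then abstracts chloride. The cation closes the same two bonds at low temperature without nucleophilic solvent or base, and loss of the silyl group on work-up gives 13.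

Step 4. Addition of the weakly nucleophilic furan to the gamma-branched iminium ion may be slow. Facial selectivity could then be eroded by background reaction, and acid-induced oligomerisation of the furan could compete. The fallback sets out from 3 and returns at 7, and it relies on auxiliary-controlled conjugate addition.
- Horner–Wadsworth–Emmons olefination of 3 with diethyl {2-oxo-2-[(4R)-2-oxo-4-phenyl-1,3-oxazolidin-3-yl]ethyl}phosphonate (LiCl, i-Pr2NEt, MeCN) should give N-enoyl oxazolidinone F2.
- The organocopper reagent made from 6 (n-BuLi; MgBr2·OEt2; CuBr·SMe2, THF, −78 to −20 °C) adds to the chelated s-cis imide anti to the phenyl group. This gives conjugate adduct F3 with C1 as R.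
- LiBH4 (Et2O, MeOH) releases the auxiliary and gives primary alcohol F4.
- Dess–Martin oxidation (NaHCO3 buffer) returns aldehyde 7.

Step 6. Chlorine transfer may be diverted to the electron-rich furan (ring chlorination or oxidative opening), or the enol ether may hydrolyse before it is chlorinated. The fallback sets out from 9 and returns at 13. It avoids electrophilic halogen and uses a sulfonate leaving group. Mukaiyama-type reductive hydration of enone 9 (Mn(dpm)3 cat., dpm = dipivaloylmethanate, PhSiH3, O2, i-PrOH, 0 °C; then P(OEt)3) places a hydroxyl group on C4 and gives tertiary alpha-hydroxy ketone F5. MsCl and Et3N (CH2Cl2, −20 °C, sulfene pathway) give tertiary alpha-mesyloxy ketone F6. Et3N in CF3CH2OH ionises it to the same cation 12 and hence to 13.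

Further compounds
F1 | step 7 | 2-(triethylsilyloxy)allyl chloride, (6R,7S)-8-(tert-butyldimethylsilyloxy)-3-chloro-3,7-dimethyl-6-(5-methylfuran-2-yl)-2-(triethylsilyloxy)oct-1-ene, C3 epimers | CC(C)(C)[Si](C)(C)OC[C@@H](C)[C@@H](CCC(C)(Cl)C(=C)O[Si](CC)(CC)CC)c1ccc(C)o1
F2 | step 4 | N-enoyl oxazolidinone, (4R)-3-[(2E,4S)-5-(tert-butyldimethylsilyloxy)-4-methylpent-2-enoyl]-4-phenyl-1,3-oxazolidin-2-one | CC(C)(C)[Si](C)(C)OC[C@@H](C)/C=C/C(=O)N1[C@H](c2ccccc2)COC1=O
F3 | step 4 | conjugate adduct, (4R)-3-[(3R,4S)-5-(tert-butyldimethylsilyloxy)-4-methyl-3-(5-methylfuran-2-yl)pentanoyl]-4-phenyl-1,3-oxazolidin-2-one | CC(C)(C)[Si](C)(C)OC[C@@H](C)[C@@H](CC(=O)N1[C@H](c2ccccc2)COC1=O)c1ccc(C)o1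
F4 | step 4 | primary alcohol, (3R,4S)-5-(tert-butyldimethylsilyloxy)-4-methyl-3-(5-methylfuran-2-yl)pentan-1-ol | CC(C)(C)[Si](C)(C)OC[C@@H](C)[C@@H](CCO)c1ccc(C)o1
F5 | step 6 | tertiary alpha-hydroxy ketone, (6R,7S)-8-(tert-butyldimethylsilyloxy)-3-hydroxy-3,7-dimethyl-6-(5-methylfuran-2-yl)octan-2-one, C3 epimers | CC(C)(C)[Si](C)(C)OC[C@@H](C)[C@@H](CCC(C)(O)C(C)=O)c1ccc(C)o1
F6 | step 6 | tertiary alpha-mesyloxy ketone, methanesulfonate of F5 | CC(C)(C)[Si](C)(C)OC[C@@H](C)[C@@H](CCC(C)(OS(C)(=O)=O)C(C)=O)c1ccc(C)o1
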